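**Retrosynthetic overview**

1. The last step joins two halves of similar size at the CH2 link: a C16 terpenoid hydroxy aldehyde (fragment A) and isovaleryl filicinic acid (fragment B, C13), by reductive Knoevenagel alkylation.
2. Fragment A: the C4 tertiary alcohol comes from the 3,4-epoxide of a Δ3-octalin aldehyde. Rings A and B are formed together by an endo intramolecular Diels–Alder reaction of an acyclic (E,E)-trienal whose single stereocentre (C7) controls C1, C5 and C10.
3. The trienal comes from a Negishi sp3–sp2 union of a chiral dienyl iodide with an (E)-β-iodo enal acetal. The iodide is made by Rh-catalysed asymmetric isopropenyl addition to 5,6-dihydro-2H-pyran-2-one, then two Wittig olefinations. The acetal is made from propynyl Grignard and orthoformate, then hydrozirconation–iodination.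
4. Fragment B: the trione ring is closed by Claisen cyclisation of methyl 2,2-dimethyl-3,5-dioxohexanoate (from methyl acetoacetate), then C-acylated with isovaleryl chloride.
5. Ring order: the lactone ring of the chiral building block is opened early; carbocyclic rings A and B form in one step; the trione ring is built separately and attached last.

Assumption: the target is one enol tautomer of a cyclic β-triketone; its tautomers, and those of compounds 28, 30 and 31, are treated as one compound each.
Decalin positions are quoted with eudesmane numbering (C1 carries the one-carbon arm, C4 the methyl and oxygen, C5 and C10 the ring fusion, C7 the isopropenyl group). The R/S label of the isopropenyl-bearing centre changes along compounds 3–17 only through CIP priority changes; that centre is never touched.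

**Fragment A, chiral dienyl iodide**

Step 1
Reactants: 1 5,6-dihydro-2H-pyran-2-one; 2 potassium trifluoro(prop-1-en-2-yl)borate
Product: 3 (4S)-4-(prop-1-en-2-yl)oxan-2-one
Conditions: [Rh(cod)2]PF6 (3 mol%), (S)-BINAP (3.3 mol%), toluene/H2O 4:1, 105 °C
Reagents that add atoms: none
Why: Rhodium-catalysed asymmetric conjugate addition (Hayashi–Miyaura type) of the alkenyl group to the cyclic enoate, in which the BINAP–rhodium alkenyl species adds to one enantioface of the s-trans-locked lactone and so sets C7 (the ligand hand is chosen by analogy with six-membered enones and the sign is checked by rotation at this stage).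

Step 2
Reactants: 3 (4S)-4-(prop-1-en-2-yl)oxan-2-one
Product: 4 (4S)-4-(prop-1-en-2-yl)oxan-2-ol (lactol, both anomers)
Conditions: iBu2AlH (1.1 equiv), CH2Cl2, −78 °C
Reagents that add atoms: none
Why: Partial hydride reduction of a lactone stops at the aluminium lactolate at low temperature and does not touch the stereocentre or the isopropenyl group.

Step 3
Reactants: 4 (4S)-4-(prop-1-en-2-yl)oxan-2-ol
Product: 6 (2E,5R)-7-hydroxy-2-methyl-5-(prop-1-en-2-yl)hept-2-enal, via open-chain hydroxy aldehyde 5 (not isolated)
Conditions: Ph3P=C(CH3)CHO (1.2 equiv), toluene, 90 °C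
Reagents that add atoms: 2-(triphenylphosphoranylidene)propanal, CC(C=O)=P(c1ccccc1)(c1ccccc1)c1ccccc1
Why: Wittig olefination of the ring-opened aldehyde with a stabilised ylide gives the (E)-2-methyl enal selectively, and the conjugated, α-branched product aldehyde is too unreactive to olefinate a second time.

Step 4
Reactants: 6 (2E,5R)-7-hydroxy-2-methyl-5-(prop-1-en-2-yl)hept-2-enal
Product: 7 (2E,5R)-7-iodo-2-methyl-5-(prop-1-en-2-yl)hept-2-enal
Conditions: I2, PPh3, imidazole, CH2Cl2, 0 °C
Reagents that add atoms: iodine, II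
Why: Appel iodination replaces the primary hydroxyl by SN2 displacement of the alkoxyphosphonium ion under near-neutral conditions that spare the enal, and it removes the hydroxyl before it can add to the enal in an oxa-Michael sense.

Step 5
Reactants: 7 (2E,5R)-7-iodo-2-methyl-5-(prop-1-en-2-yl)hept-2-enal
Product: 8 (3E,6R)-8-iodo-3-methyl-6-(prop-1-en-2-yl)octa-1,3-diene
Conditions: Ph3PCH3Br, KOtBu, THF, 0 °C; then 7, −78 → 0 °C
Reagents that add atoms: methyltriphenylphosphonium bromide, C[P+](c1ccccc1)(c1ccccc1)c1ccccc1.[Br-]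
Why: Wittig methylenation of the aldehyde is far faster than alkylation of the ylide by the primary iodide and leaves the (E) trisubstituted alkene intact, giving the (E)-1,3-diene.

**Fragment A, iodo enal acetal**

Step 6
Reactants: 9 prop-1-yn-1-ylmagnesium bromide; 10 trimethyl orthoformate
Product: 11 1,1-dimethoxybut-2-yne
Conditions: THF then toluene, 80 °C; then H2O
Reagents that add atoms: none
Why: Bodroux–Chichibabin-type substitution in which the alkynyl Grignard reagent displaces one methoxide of the orthoester through the dialkoxycarbenium ion to give the alkynyl acetal.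

Step 7
Reactants: 11 1,1-dimethoxybut-2-yne
Product: 13 (2E)-3-iodo-1,1-dimethoxybut-2-ene, via alkenylzirconocene chloride 12 (not isolated)
Conditions: Cp2Zr(H)Cl (1.5 equiv), THF, 25 → 45 °C; then I2, 0 °C
Reagents that add atoms: iodine, II
Why: Hydrozirconation adds Zr–H syn across the alkyne and, after equilibration, places zirconium on the methyl-bearing carbon away from the branched acetal, and iodinolysis of the C–Zr bond with retention gives the (E)-vinyl iodide with iodine trans to the acetal carbon.

**Fragment A, union and ring formation**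

Step 8
Reactants: 8 (3E,6R)-8-iodo-3-methyl-6-(prop-1-en-2-yl)octa-1,3-diene; 13 (2E)-3-iodo-1,1-dimethoxybut-2-ene
Product: 17 (2E,6S,8E)-3,9-dimethyl-6-(prop-1-en-2-yl)undeca-2,8,10-trienal, via alkyllithium 14 (not isolated), via alkylzinc chloride 15 (not isolated), via trienal dimethyl acetal 16 (not isolated)
Conditions: 8, t-BuLi (2.1 equiv), Et2O, −78 °C; ZnCl2 (THF), −78 → 0 °C; 13, Pd(PPh3)4 (5 mol%), THF, 25 °C; then 1 M HCl, THF, 0 °C
Reagents that add atoms: water, O
Why: Negishi sp3–sp2 cross-coupling in which iodine–lithium exchange and transmetalation give a primary alkylzinc that couples with the vinyl iodide under zerovalent palladium catalysis with retention of the (E) geometry, after which mild acid hydrolysis of the acetal releases the (E)-enal.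

Step 9
Reactants: 17 (2E,6S,8E)-3,9-dimethyl-6-(prop-1-en-2-yl)undeca-2,8,10-trienal
Product: 18 (1S,4aR,6S,8aS)-4,8a-dimethyl-6-(prop-1-en-2-yl)-1,2,4a,5,6,7,8,8a-octahydronaphthalene-1-carbaldehyde
Conditions: Me2AlCl (1.1 equiv), CH2Cl2, −78 → −20 °C; then 1 M HCl
Reagents that add atoms: none
Why: Lewis acid-promoted intramolecular Diels–Alder reaction forms rings A and B at once, the (E)-enal placing CHO cis to the new angular methyl (C1 and C10), the formyl-endo transition state giving the trans ring fusion (C5), and the chair-like tether with the isopropenyl group equatorial relaying the C7 configuration to all three new centres.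

Step 10
Reactants: 18 (1S,4aR,6S,8aS)-4,8a-dimethyl-6-(prop-1-en-2-yl)-1,2,4a,5,6,7,8,8a-octahydronaphthalene-1-carbaldehyde
Product: 19 3,4-epoxide of 18 with oxygen anti to the C10 methyl (1S,3S,4R,5S,7S,10S in eudesmane numbering)
Conditions: mCPBA (1.05 equiv), NaHCO3, CH2Cl2, −20 → 0 °C
Reagents that add atoms: 3-chloroperbenzoic acid, OOC(=O)c1cccc(Cl)c1
Why: Prilezhaev epoxidation is faster at the trisubstituted ring alkene than at the 1,1-disubstituted isopropenyl group, and the peracid approaches the face opposite the axial angular methyl, which fixes the C4–O bond on the side required in the target.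

Step 11
Reactants: 19 3,4-epoxy aldehyde
Product: 21 (1S,4S,4aR,7S,8aS)-4-(hydroxymethyl)-1,4a-dimethyl-7-(prop-1-en-2-yl)decahydronaphthalen-1-ol, via epoxy alcohol 20 (not isolated)
Conditions: LiEt3BH (4 equiv), THF, 0 → 65 °C; then H2O
Reagents that add atoms: none
Why: Hydride reduction in which the aldehyde is reduced first and the epoxide is then opened by SN2 attack at the secondary C3 (the tertiary C4 is shielded by the syn-axial angular methyl), so the C4–O bond keeps its configuration and the equatorial tertiary alcohol with axial methyl results.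

Step 12
Reactants: 21 diol
Product: 22 (1S,4S,4aS,6S,8aS)-4-hydroxy-4,8a-dimethyl-6-(prop-1-en-2-yl)decahydronaphthalene-1-carbaldehyde
Conditions: Dess–Martin periodinane (1.2 equiv), NaHCO3, CH2Cl2, 0 → 25 °C
Reagents that add atoms: none
Why: Dess–Martin oxidation converts only the primary alcohol because the tertiary alcohol cannot be oxidised, and the equatorial C1 aldehyde is the thermodynamically preferred epimer so C1 is not at risk.

**Fragment B**

Step 13
Reactants: 23 methyl acetoacetate
Product: 25 methyl 2,2-dimethyl-3-oxobutanoate, via methyl 2-methyl-3-oxobutanoate 24 (not isolated)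
Conditions: MeI (2.5 equiv), K2CO3, acetone, reflux
Reagents that add atoms: iodomethane, CI
Why: Double SN2 C-alkylation of the β-keto ester enolate at the doubly activated carbon installs the gem-dimethyl group and blocks that position for the later Claisen steps.

Step 14
Reactants: 25 methyl 2,2-dimethyl-3-oxobutanoate; 26 N-methoxy-N-methylacetamide
Product: 27 methyl 2,2-dimethyl-3,5-dioxohexanoate
Conditions: LiN(iPr)2 (1.1 equiv), THF, −78 °C; then 26, −78 → 0 °C; 1 M HCl
Reagents that add atoms: none
Why: Crossed Claisen-type acylation in which the only enolisable position (the acetyl methyl) gives a lithium enolate that adds to the Weinreb amide to form a stable chelate, released on work-up as the β-diketone without over-reaction.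

Step 15
Reactants: 27 methyl 2,2-dimethyl-3,5-dioxohexanoate
Product: 28 3,5-dihydroxy-4,4-dimethylcyclohexa-2,5-dien-1-one (filicinic acid)
Conditions: LiN(iPr)2 (3.2 equiv), THF, −78 → 25 °C; then 2 M HCl
Reagents that add atoms: none
Why: Intramolecular Claisen (Dieckmann-type) condensation in which the terminal carbanion of the β-diketone dianion attacks the ester in a six-membered ring closure, driven by formation of the stable enolised triketone anion.

Step 16
Reactants: 28 filicinic acid; 29 3-methylbutanoyl chloride
Product: 30 3,5-dihydroxy-6,6-dimethyl-2-(3-methylbutanoyl)cyclohexa-2,4-dien-1-one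
Conditions: AlCl3 (3 equiv), CH2Cl2/PhNO2, 0 → 25 °C
Reagents that add atoms: none
Why: Friedel–Crafts-type C-acylation of the electron-rich enolised triketone at one of its two equivalent ring CH positions, after which the chelated β-triketone is deactivated towards a second acylation.

**Late coupling**

Step 17
Reactants: 22 hydroxy aldehyde (fragment A); 30 isovaleryl filicinic acid (fragment B)
Product: 32 4-{[(1R,4S,4aS,6S,8aR)-4-hydroxy-4,8a-dimethyl-6-(prop-1-en-2-yl)decahydronaphthalen-1-yl]methyl}-3,5-dihydroxy-6,6-dimethyl-2-(3-methylbutanoyl)cyclohexa-2,4-dien-1-one, via alkylidene triketone 31 (not isolated)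
Conditions: L-proline (20 mol%), Hantzsch ester (1.3 equiv), CH2Cl2, 25 → 40 °C
Reagents that add atoms: none
Why: Organocatalytic reductive Knoevenagel alkylation in which the aldehyde condenses with the only free ring CH of 30 to an alkylidene (ortho-quinone-methide-like) intermediate that is reduced at once by conjugate hydride transfer from the Hantzsch ester, forming the CH2 link without touching any stereocentre.

**Compound list**

1 | 5,6-dihydro-2H-pyran-2-one | O=C1C=CCCO1 | starting material
2 | potassium trifluoro(prop-1-en-2-yl)borate | [K+].C=C(C)[B-](F)(F)F | starting material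
3 | (4S)-4-(prop-1-en-2-yl)oxan-2-one | C=C(C)[C@@H]1CC(=O)OCC1 | intermediate
4 | (4S)-4-(prop-1-en-2-yl)oxan-2-ol (both anomers) | C=C(C)[C@@H]1CC(O)OCC1 | intermediate
5 | (3S)-5-hydroxy-3-(prop-1-en-2-yl)pentanal | C=C(C)[C@@H](CCO)CC=O | intermediate
6 | (2E,5R)-7-hydroxy-2-methyl-5-(prop-1-en-2-yl)hept-2-enal | C=C(C)[C@@H](CCO)C/C=C(\C)C=O | intermediate
7 | (2E,5R)-7-iodo-2-methyl-5-(prop-1-en-2-yl)hept-2-enal | C=C(C)[C@@H](CCI)C/C=C(\C)C=O | intermediate
8 | (3E,6R)-8-iodo-3-methyl-6-(prop-1-en-2-yl)octa-1,3-diene | C=C(C)[C@@H](CCI)C/C=C(\C)C=C | intermediate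
9 | prop-1-yn-1-ylmagnesium bromide | CC#C[Mg]Br | starting material
10 | trimethyl orthoformate | COC(OC)OC | starting material
11 | 1,1-dimethoxybut-2-yne | CC#CC(OC)OC | intermediate
12 | chlorobis(cyclopentadienyl)[(2E)-4,4-dimethoxybut-2-en-2-yl]zirconium | C/C(=C\C(OC)OC)[Zr](Cl)(C1C=CC=C1)C1C=CC=C1 | intermediate
13 | (2E)-3-iodo-1,1-dimethoxybut-2-ene | C/C(I)=C\C(OC)OC | intermediate
14 | [(3S,5E)-6-methyl-3-(prop-1-en-2-yl)octa-5,7-dien-1-yl]lithium | C=C(C)[C@@H](CC[Li])C/C=C(\C)C=C | intermediate
15 | chloro[(3R,5E)-6-methyl-3-(prop-1-en-2-yl)octa-5,7-dien-1-yl]zinc | C=C(C)[C@@H](CC[Zn]Cl)C/C=C(\C)C=C | intermediate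
16 | (2E,6S,8E)-1,1-dimethoxy-3,9-dimethyl-6-(prop-1-en-2-yl)undeca-2,8,10-triene | C=C(C)[C@@H](CC/C(C)=C/C(OC)OC)C/C=C(\C)C=C | intermediate
17 | (2E,6S,8E)-3,9-dimethyl-6-(prop-1-en-2-yl)undeca-2,8,10-trienal | C=C(C)[C@@H](CC/C(C)=C/C=O)C/C=C(\C)C=C | intermediate
18 | (1S,4aR,6S,8aS)-4,8a-dimethyl-6-(prop-1-en-2-yl)-1,2,4a,5,6,7,8,8a-octahydronaphthalene-1-carbaldehyde | C=C(C)[C@H]1CC[C@]2(C)[C@@H](C=O)CC=C(C)[C@H]2C1 | intermediate
19 | 3,4-epoxide of 18, oxygen anti to the C10 methyl (1S,3S,4R,5S,7S,10S, eudesmane numbering) | C=C(C)[C@H]1CC[C@]2(C)[C@@H](C=O)C[C@@H]3O[C@]3(C)[C@H]2C1 | intermediate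
20 | epoxy alcohol, the C1 CH2OH analogue of 19 (1S,3S,4R,5S,7S,10R, eudesmane numbering) | C=C(C)[C@H]1CC[C@]2(C)[C@@H](CO)C[C@@H]3O[C@]3(C)[C@H]2C1 | intermediate
21 | (1S,4S,4aR,7S,8aS)-4-(hydroxymethyl)-1,4a-dimethyl-7-(prop-1-en-2-yl)decahydronaphthalen-1-ol | C=C(C)[C@H]1CC[C@]2(C)[C@@H](CO)CC[C@](C)(O)[C@H]2C1 | intermediate
22 | (1S,4S,4aS,6S,8aS)-4-hydroxy-4,8a-dimethyl-6-(prop-1-en-2-yl)decahydronaphthalene-1-carbaldehyde | C=C(C)[C@H]1CC[C@]2(C)[C@@H](C=O)CC[C@](C)(O)[C@H]2C1 | intermediate
23 | methyl acetoacetate | COC(=O)CC(C)=O | starting material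
24 | methyl 2-methyl-3-oxobutanoate | COC(=O)C(C)C(C)=O | intermediate
25 | methyl 2,2-dimethyl-3-oxobutanoate | COC(=O)C(C)(C)C(C)=O | intermediate
26 | N-methoxy-N-methylacetamide | CC(=O)N(C)OC | starting material
27 | methyl 2,2-dimethyl-3,5-dioxohexanoate | COC(=O)C(C)(C)C(=O)CC(C)=O | intermediate
28 | 3,5-dihydroxy-4,4-dimethylcyclohexa-2,5-dien-1-one (filicinic acid) | CC1(C)C(O)=CC(=O)C=C1O | intermediate
29 | 3-methylbutanoyl chloride | CC(C)CC(Cl)=O | starting material
30 | 3,5-dihydroxy-6,6-dimethyl-2-(3-methylbutanoyl)cyclohexa-2,4-dien-1-one | CC(C)CC(=O)C1=C(O)C=C(O)C(C)(C)C1=O | intermediate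
31 | alkylidene triketone from 22 and 30 (exocyclic alkene geometry not defined) | C=C(C)[C@H]1CC[C@]2(C)[C@@H](C=C3C(=O)C(C)(C)C(=O)C(C(=O)CC(C)C)=C3O)CC[C@](C)(O)[C@H]2C1 | intermediate
32 | 4-{[(1R,4S,4aS,6S,8aR)-4-hydroxy-4,8a-dimethyl-6-(prop-1-en-2-yl)decahydronaphthalen-1-yl]methyl}-3,5-dihydroxy-6,6-dimethyl-2-(3-methylbutanoyl)cyclohexa-2,4-dien-1-one | C=C(C)[C@H]1CC[C@]2(C)[C@@H](CC3=C(O)C(C)(C)C(=O)C(C(=O)CC(C)C)=C3O)CC[C@](C)(O)[C@H]2C1 | target

**Totals and risks**

Total step count: 17. Longest linear sequence: 11 steps (steps 1–5, 8–12 and 17). The iodo acetal branch (steps 6–7) and the fragment B branch (steps 13–16) run in parallel.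

The three steps most likely to fail:

Step 8 (sp3–sp2 union). The alkyllithium is generated next to a conjugated diene, and the alkylzinc can undergo β-hydride elimination on palladium. The fallback sets out from 8 and comes back at 17, and it makes no organometallic from 8. Iodide 8 is alkylated with LiC≡CH·H2NCH2CH2NH2 in DMSO to give the terminal alkyne (3E,6S)-3-methyl-6-(prop-1-en-2-yl)deca-1,3-dien-9-yne F1. Zirconium-catalysed methylalumination of the alkyne (Me3Al, Cp2ZrCl2 cat., CH2Cl2), then n-BuLi and (CH2O)n, gives the (E)-allylic alcohol (2E,6S,8E)-3,9-dimethyl-6-(prop-1-en-2-yl)undeca-2,8,10-trien-1-ol F2 by syn carbometalation. MnO2 in CH2Cl2 then returns the route to trienal 17.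

Step 9 (intramolecular Diels–Alder). The β,β-disubstituted enal is a sluggish dienophile, the diene is acid-sensitive, and facial control rests on one remote stereocentre. The fallback sets out from acetal 16 (isolated by leaving out the acid treatment in step 8) and comes back at 18. Catalytic Me3SiOTf in CH2Cl2 at −78 °C ionises the allylic acetal to a methoxyallyl cation, a much more reactive dienophile (cationic, Gassman-type cycloaddition). The cycloadduct is trapped as the acetal (1S,4aR,6S,8aS)-1-(dimethoxymethyl)-4,8a-dimethyl-6-(prop-1-en-2-yl)-1,2,4a,5,6,7,8,8a-octahydronaphthalene F3. Hydrolysis with pyridinium tosylate in wet acetone gives 18.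

Step 11 (epoxide opening). Hydride must attack C3 in the stereoelectronically less favoured diequatorial sense, so the opening may be slow or take another course. The fallback sets out from 19 and comes back at 21 by an electron-transfer mechanism that has no backside-attack requirement. NaBH4 in MeOH at 0 °C gives epoxy alcohol 20, which is now isolated. Treatment with n-BuLi (1 equiv) and then lithium 4,4′-di-tert-butylbiphenylide (2.2 equiv) in THF at −78 °C cleaves the C–O bond to the less substituted carbon. This gives the C3-lithiated dilithium dialkoxide of the 1-(oxidomethyl)-4-oxido decalin F4, and a MeOH quench delivers diol 21.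

**Further compounds**

F1 | step 8 | (3E,6S)-3-methyl-6-(prop-1-en-2-yl)deca-1,3-dien-9-yne | C=C(C)[C@@H](CCC#C)C/C=C(\C)C=C
F2 | step 8 | (2E,6S,8E)-3,9-dimethyl-6-(prop-1-en-2-yl)undeca-2,8,10-trien-1-ol | C=C(C)[C@@H](CC/C(C)=C/CO)C/C=C(\C)C=C
F3 | step 9 | (1S,4aR,6S,8aS)-1-(dimethoxymethyl)-4,8a-dimethyl-6-(prop-1-en-2-yl)-1,2,4a,5,6,7,8,8a-octahydronaphthalene | C=C(C)[C@H]1CC[C@]2(C)[C@@H](C(OC)OC)CC=C(C)[C@H]2C1
F4 | step 11 | C3-lithiated dilithium dialkoxide of the 1-(oxidomethyl)-4-oxido decalin (C3 configuration not defined) | C=C(C)[C@H]1CC[C@]2(C)[C@@H](CO[Li])CC([Li])[C@](C)(O[Li])[C@H]2C1
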